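**Retrosynthetic overview**
1. Dihydrofuran (last ring): dehydration of a C15 lactol, which forms when a C15 aldehyde and the C16 alcohol are unmasked at the very end.
2. Spiro-tetrahydrofuran (C9–O bond): 5-exo, trans-diaxial opening of an 8β,9β-epoxide (directed by the 7β-OH) by the C13 tertiary alcohol; this fixes C8 and C9.
3. Ring B oxygens: allylic oxidation of the Δ8 alkene to the 8-en-7-one, α'-hydroxylation at C6, reduction to the 7β-ol.
4. Key C12–C13 bond: aldol addition of the lithium enolate of an (S)-malic acid-derived dioxolanone (fragment 2, sets C13) to a sclareolide-derived C12 aldehyde (fragment 1), then C12 deoxygenation.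
5. Ring order: rings A/B intact from (+)-sclareolide, then the spiro-tetrahydrofuran, then the dihydrofuran.

Assumption: labdane numbering with α/β descriptors (C20 methyl β) is used; the target is read as (13S)-7β-acetoxy-9α,13:15,16-diepoxy-8β-hydroxylabd-14-en-6-one in the normal (5α-H, 10β-CH3) series of (+)-sclareolide.

**Route**

Step 1
Reactants: 1 (+)-sclareolide
Product: 2 methyl 13,14,15,16-tetranorlabd-8-en-12-oate
Conditions: conc. H2SO4, MeOH, rt → 50 °C
Reagents that add atoms: methanol (CO)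
Why: Acid-catalysed lactone methanolysis followed by E1 dehydration of the tertiary C8 alcohol under equilibrating conditions funnels the alkene isomers to the tetrasubstituted Δ8(9) ester (residual Δ7/Δ8(17) isomers removed on AgNO3-impregnated silica) without touching C5 or C10.

Step 2
Reactants: 2 methyl 13,14,15,16-tetranorlabd-8-en-12-oate
Product: 3 13,14,15,16-tetranorlabd-8-en-12-ol
Conditions: LiAlH4, THF, 0 °C → rt; H2O work-up
Reagents that add atoms: none
Why: Standard LiAlH4 ester reduction, the hindered tetrasubstituted alkene being inert.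

Step 3
Reactants: 3 13,14,15,16-tetranorlabd-8-en-12-ol
Product: 4 13,14,15,16-tetranorlabd-8-en-12-al
Conditions: Dess–Martin periodinane, pyridine, CH2Cl2, 0 °C
Reagents that add atoms: none
Why: Dess–Martin oxidation under pyridine buffering gives the β,γ-unsaturated aldehyde without migration of the alkene into conjugation; it is used at once.

Step 4
Reactants: 5 (S)-malic acid
Product: 6 2-[(2S,4S)-2-tert-butyl-5-oxo-1,3-dioxolan-4-yl]acetic acid
Conditions: t-BuCHO, p-TsOH (cat.), H2SO4 (cat.), pentane, reflux, Dean–Stark; recrystallise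
Reagents that add atoms: pivalaldehyde (CC(C)(C)C=O)
Why: Acid-catalysed acetalisation of the α-hydroxy acid unit (Seebach dioxolanone formation) gives the acetal-lactone, and the new acetal centre is set by the existing carbinol centre because the cis (2S,4S) isomer is thermodynamically favoured and crystallises.

Step 5
Reactants: 6 2-[(2S,4S)-2-tert-butyl-5-oxo-1,3-dioxolan-4-yl]acetic acid
Product: 7 (2S,5S)-2-tert-butyl-5-(2-hydroxyethyl)-1,3-dioxolan-4-one
Conditions: BH3·SMe2, THF, 0 °C → rt; H2O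
Reagents that add atoms: none
Why: Borane reduces the free carboxylic acid chemoselectively (acyloxyborane pathway) in the presence of the acetal-lactone, and the alcohol is silylated directly to prevent translactonisation.

Step 6
Reactants: 7 (2S,5S)-2-tert-butyl-5-(2-hydroxyethyl)-1,3-dioxolan-4-one
Product: 8 (2S,5S)-2-tert-butyl-5-[2-(tert-butyldimethylsilyloxy)ethyl]-1,3-dioxolan-4-one
Conditions: TBSCl, imidazole, CH2Cl2, 0 °C
Reagents that add atoms: tert-butyldimethylsilyl chloride (CC(C)(C)[Si](C)(C)Cl)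
Why: Imidazole-mediated silylation of the primary alcohol leaves the C5–H as the only acidic site for the enolisation that follows.

Step 7
Reactants: 8 (2S,5S)-2-tert-butyl-5-[2-(tert-butyldimethylsilyloxy)ethyl]-1,3-dioxolan-4-one; 4 13,14,15,16-tetranorlabd-8-en-12-al
Product: 10 (2S,5R)-2-tert-butyl-5-[2-(tert-butyldimethylsilyloxy)ethyl]-5-(12-hydroxy-13,14,15,16-tetranorlabd-8-en-12-yl)-1,3-dioxolan-4-one (C12 epimers), via lithium enolate 9 (not isolated)
Conditions: LiN(iPr)2, THF, −78 °C; then 4, −78 °C; AcOH quench at −78 °C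
Reagents that add atoms: none
Why: Intermolecular aldol addition with Seebach self-regeneration of stereocentres: the aldehyde is attacked from the enolate face anti to tert-butyl, so C12 takes the place of the former C13–H with retention and fixes the 13S quaternary centre, while low temperature and a cold acid quench suppress enolisation of 4 and retro-aldol (the C12 carbinol epimers are inconsequential).

Step 8
Reactants: 10 aldol adduct
Product: 11 12-O-(phenoxythiocarbonyl) derivative of 10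
Conditions: PhOC(=S)Cl, pyridine, DMAP (cat.), CH2Cl2, 0 °C → rt
Reagents that add atoms: O-phenyl chlorothionoformate (S=C(Cl)Oc1ccccc1)
Why: DMAP-catalysed acylation of the hindered secondary alcohol under non-alkoxide conditions (no retro-aldol) installs the radical leaving group.

Step 9
Reactants: 11 thionocarbonate
Product: 12 (2S,5S)-2-tert-butyl-5-[2-(tert-butyldimethylsilyloxy)ethyl]-5-(13,14,15,16-tetranorlabd-8-en-12-yl)-1,3-dioxolan-4-one
Conditions: Bu3SnH, AIBN (cat.), toluene, 100 °C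
Reagents that add atoms: none
Why: Barton–McCombie deoxygenation: the stannyl radical adds to C=S, the C12–O bond fragments and the secondary radical is reduced by Bu3SnH, which leaves alkene, acetal-lactone and silyl ether intact and removes the only uncontrolled stereocentre.

Step 10
Reactants: 12 deoxygenated dioxolanone
Product: 13 (2S,5S)-2-tert-butyl-5-[2-(tert-butyldimethylsilyloxy)ethyl]-5-(7-oxo-13,14,15,16-tetranorlabd-8-en-12-yl)-1,3-dioxolan-4-one
Conditions: CrO3, 3,5-dimethylpyrazole, CH2Cl2, −20 °C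
Reagents that add atoms: chromium trioxide (O=[Cr](=O)=O)
Why: Allylic C–H oxidation with the CrO3·3,5-dimethylpyrazole complex occurs at the ring methylene C7, which is more accessible than the neopentyl-like C11 and the C17 methyl, giving the tetrasubstituted enone.

Step 11
Reactants: 13 enone
Product: 15 (2S,5S)-2-tert-butyl-5-[2-(tert-butyldimethylsilyloxy)ethyl]-5-(6α-hydroxy-7-oxo-13,14,15,16-tetranorlabd-8-en-12-yl)-1,3-dioxolan-4-one, via potassium dienolate 14 (not isolated)
Conditions: KN(SiMe3)2, THF, −78 °C; then 2-(phenylsulfonyl)-3-phenyloxaziridine, −78 °C; AcOH quench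
Reagents that add atoms: 2-(phenylsulfonyl)-3-phenyloxaziridine (O=S(=O)(c1ccccc1)N1OC1c1ccccc1)
Why: Kinetic α'-deprotonation at C6 gives the cross-conjugated dienolate, and Davis enolate hydroxylation occurs from the α face because the β face of C6 is blocked by the axial C4 and C10 methyls, giving the equatorial 6α-alcohol.

Step 12
Reactants: 15 6α-hydroxy enone
Product: 16 (2S,5S)-2-tert-butyl-5-[2-(tert-butyldimethylsilyloxy)ethyl]-5-[6α-(tert-butyldimethylsilyloxy)-7-oxo-13,14,15,16-tetranorlabd-8-en-12-yl]-1,3-dioxolan-4-one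
Conditions: TBSOTf, 2,6-lutidine, CH2Cl2, −78 → 0 °C
Reagents that add atoms: tert-butyldimethylsilyl triflate (CC(C)(C)[Si](C)(C)OS(=O)(=O)C(F)(F)F)
Why: Silylation of the α-ketol with the reactive triflate under non-enolising conditions protects O6 and prevents ketol isomerisation.

Step 13
Reactants: 16 silylated enone
Product: 17 (13S)-6α,15-bis(tert-butyldimethylsilyloxy)labd-8-ene-7β,13,16-triol
Conditions: LiAlH4, THF, −78 → −20 °C; H2O work-up
Reagents that add atoms: none
Why: LiAlH4 reduction: 1,2-hydride addition to the enone along the axial α trajectory gives the equatorial 7β-allylic alcohol (trans to the 6α-silyloxy group), and the dioxolanone is reductively opened to the 13,16-diol with C13 unchanged, the low temperature avoiding 6→7 silyl migration.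

Step 14
Reactants: 17 triol
Product: 19 (13S)-6α,15-bis(tert-butyldimethylsilyloxy)-16-(4-methoxybenzyloxy)labd-8-ene-7β,13-diol, via stannylene acetal 18 (not isolated)
Conditions: Bu2SnO, toluene, reflux (Dean–Stark); then 4-MeOC6H4CH2Cl, Bu4NI (cat.), 80 °C
Reagents that add atoms: 4-methoxybenzyl chloride (COc1ccc(CCl)cc1)
Why: A stannylene acetal can form only across the 13,16-diol and is alkylated at its primary oxygen (regioselective Williamson etherification), leaving the tertiary 13-OH and the hindered 7β-OH free.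

Step 15
Reactants: 19 PMB ether
Product: 20 (13S)-6α,15-bis(tert-butyldimethylsilyloxy)-8β,9β-epoxy-16-(4-methoxybenzyloxy)labdane-7β,13-diol
Conditions: VO(acac)2 (5 mol %), t-BuOOH, CH2Cl2, 0 °C → rt
Reagents that add atoms: tert-butyl hydroperoxide (CC(C)(C)OO)
Why: Vanadium-catalysed hydroxyl-directed epoxidation: the allylic 7β-OH delivers the peroxide to the β face of the tetrasubstituted alkene, overriding the steric bias of the C10 methyl and setting C8 and C9 as the 8β,9β-epoxide.

Step 16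
Reactants: 20 epoxy diol
Product: 21 (13S)-6α,15-bis(tert-butyldimethylsilyloxy)-9α,13-epoxy-16-(4-methoxybenzyloxy)labdane-7β,8β-diol
Conditions: camphorsulfonic acid (10 mol %), CH2Cl2, 0 °C
Reagents that add atoms: none
Why: Acid-catalysed 5-exo-tet epoxide opening by the tertiary C13 alcohol at C9 with inversion in the trans-diaxial (Fürst–Plattner) sense gives the 9α-ether oxygen and the axial 8β-OH, while C13 is retained because its C–O bond is not broken.

Step 17
Reactants: 21 spiro ether diol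
Product: 22 (13S)-7β-acetoxy-6α,15-bis(tert-butyldimethylsilyloxy)-9α,13-epoxy-16-(4-methoxybenzyloxy)labdan-8β-ol
Conditions: Ac2O, DMAP, pyridine, rt → 40 °C
Reagents that add atoms: acetic anhydride (CC(=O)OC(C)=O)
Why: DMAP-catalysed acetylation occurs only at the secondary 7β-OH, the tertiary axial 8β-OH being unreactive.

Step 18
Reactants: 22 acetate
Product: 23 (13S)-7β-acetoxy-9α,13-epoxy-16-(4-methoxybenzyloxy)labdane-6α,8β,15-triol
Conditions: HF·pyridine, pyridine, THF, 0 °C → rt
Reagents that add atoms: none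
Why: Fluoride desilylation of both silyl ethers under buffered, mildly acidic conditions leaves PMB ether, acetate and spiro ether intact and disfavours 7→6 acetyl migration.

Step 19
Reactants: 23 triol
Product: 24 (13S)-7β-acetoxy-9α,13-epoxy-8β-hydroxy-16-(4-methoxybenzyloxy)-6-oxolabdan-15-al
Conditions: Dess–Martin periodinane, pyridine, CH2Cl2, 0 °C → rt
Reagents that add atoms: none
Why: Dess–Martin oxidation converts the 6α-alcohol into the ketone and the primary alcohol into the aldehyde in one operation (tertiary alcohol, acetate and PMB ether inert), and the equatorial 7β-acetate is the preferred epimer next to the new ketone; the β-alkoxy aldehyde is kept neutral and used at once.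

Step 20
Reactants: 24 keto aldehyde
Product: 26 (13S)-7β-acetoxy-9α,13:15,16-diepoxy-8β,15-dihydroxylabdan-6-one (lactol; C15 anomers), via hydroxy aldehyde 25 (not isolated)
Conditions: DDQ, CH2Cl2/pH 7 buffer, 0 °C → rt
Reagents that add atoms: none
Why: Oxidative PMB cleavage with DDQ under neutral conditions frees the C16 alcohol, which adds at once to the C15 aldehyde to close the five-membered lactol.

Step 21
Reactants: 26 lactol
Product: 28 (13S)-7β-acetoxy-9α,13:15,16-diepoxy-8β-hydroxylabd-14-en-6-one (target), via lactol mesylate 27 (not isolated)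
Conditions: MsCl, Et3N, CH2Cl2, −20 → 40 °C; chromatography on Et3N-washed silica
Reagents that add atoms: none
Why: Mesylation of the lactol hydroxyl and base-mediated elimination (the only β-hydrogens are at C14) give the 2,3-dihydrofuran enol ether under non-acidic conditions without touching any stereocentre.

**Compound list**
1 | (+)-sclareolide | C1C[C@H]2C(C)(C)CCC[C@]2(C)[C@H]3CC(=O)O[C@]13C | starting material
2 | methyl 13,14,15,16-tetranorlabd-8-en-12-oate (5α-H, 10β-CH3) | COC(=O)CC1=C(C)CC[C@H]2C(C)(C)CCC[C@]12C | intermediate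
3 | 13,14,15,16-tetranorlabd-8-en-12-ol | OCCC1=C(C)CC[C@H]2C(C)(C)CCC[C@]12C | intermediate
4 | 13,14,15,16-tetranorlabd-8-en-12-al | O=CCC1=C(C)CC[C@H]2C(C)(C)CCC[C@]12C | intermediate
5 | (S)-malic acid | OC(=O)C[C@H](O)C(=O)O | starting material
6 | 2-[(2S,4S)-2-tert-butyl-5-oxo-1,3-dioxolan-4-yl]acetic acid (cis) | CC(C)(C)[C@H]1O[C@@H](CC(=O)O)C(=O)O1 | intermediate
7 | (2S,5S)-2-tert-butyl-5-(2-hydroxyethyl)-1,3-dioxolan-4-one (cis) | CC(C)(C)[C@H]1O[C@@H](CCO)C(=O)O1 | intermediate
8 | (2S,5S)-2-tert-butyl-5-[2-(tert-butyldimethylsilyloxy)ethyl]-1,3-dioxolan-4-one (cis) | CC(C)(C)[C@H]1O[C@@H](CCO[Si](C)(C)C(C)(C)C)C(=O)O1 | intermediate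
9 | lithium enolate of 8 | CC(C)(C)[C@H]1OC(CCO[Si](C)(C)C(C)(C)C)=C([O-])O1.[Li+] | intermediate
10 | (2S,5R)-2-tert-butyl-5-[2-(tert-butyldimethylsilyloxy)ethyl]-5-(12-hydroxy-13,14,15,16-tetranorlabd-8-en-12-yl)-1,3-dioxolan-4-one (labdane chain trans to tert-butyl; C12 epimers) | CC(C)(C)[C@H]1O[C@@](C(O)CC2=C(C)CC[C@H]3C(C)(C)CCC[C@]23C)(CCO[Si](C)(C)C(C)(C)C)C(=O)O1 | intermediate
11 | 12-O-(phenoxythiocarbonyl) derivative of 10 (C12 epimers) | CC(C)(C)[C@H]1O[C@@](C(OC(=S)Oc4ccccc4)CC2=C(C)CC[C@H]3C(C)(C)CCC[C@]23C)(CCO[Si](C)(C)C(C)(C)C)C(=O)O1 | intermediate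
12 | (2S,5S)-2-tert-butyl-5-[2-(tert-butyldimethylsilyloxy)ethyl]-5-(13,14,15,16-tetranorlabd-8-en-12-yl)-1,3-dioxolan-4-one | CC(C)(C)[C@H]1O[C@@](CCC2=C(C)CC[C@H]3C(C)(C)CCC[C@]23C)(CCO[Si](C)(C)C(C)(C)C)C(=O)O1 | intermediate
13 | 7-oxo derivative of 12 (8-en-7-one) | CC(C)(C)[C@H]1O[C@@](CCC2=C(C)C(=O)C[C@H]3C(C)(C)CCC[C@]23C)(CCO[Si](C)(C)C(C)(C)C)C(=O)O1 | intermediate
14 | potassium 6,8-dien-7-olate of 13 | CC(C)(C)[C@H]1O[C@@](CCC2=C(C)C([O-])=C[C@H]3C(C)(C)CCC[C@]23C)(CCO[Si](C)(C)C(C)(C)C)C(=O)O1.[K+] | intermediate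
15 | 6α-hydroxy-7-oxo derivative of 12 | CC(C)(C)[C@H]1O[C@@](CCC2=C(C)C(=O)[C@H](O)[C@H]3C(C)(C)CCC[C@]23C)(CCO[Si](C)(C)C(C)(C)C)C(=O)O1 | intermediate
16 | 6α-(tert-butyldimethylsilyloxy)-7-oxo derivative of 12 | CC(C)(C)[C@H]1O[C@@](CCC2=C(C)C(=O)[C@H](O[Si](C)(C)C(C)(C)C)[C@H]3C(C)(C)CCC[C@]23C)(CCO[Si](C)(C)C(C)(C)C)C(=O)O1 | intermediate
17 | (13S)-6α,15-bis(tert-butyldimethylsilyloxy)labd-8-ene-7β,13,16-triol | OC[C@@](O)(CCO[Si](C)(C)C(C)(C)C)CCC1=C(C)[C@@H](O)[C@H](O[Si](C)(C)C(C)(C)C)[C@H]2C(C)(C)CCC[C@]12C | intermediate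
18 | 13,16-O-dibutylstannylene acetal of 17 | CCCC[Sn]1(CCCC)OC[C@@](O1)(CCO[Si](C)(C)C(C)(C)C)CCC2=C(C)[C@@H](O)[C@H](O[Si](C)(C)C(C)(C)C)[C@H]3C(C)(C)CCC[C@]23C | intermediate
19 | (13S)-6α,15-bis(tert-butyldimethylsilyloxy)-16-(4-methoxybenzyloxy)labd-8-ene-7β,13-diol | COc1ccc(COC[C@@](O)(CCO[Si](C)(C)C(C)(C)C)CCC2=C(C)[C@@H](O)[C@H](O[Si](C)(C)C(C)(C)C)[C@H]3C(C)(C)CCC[C@]23C)cc1 | intermediate
20 | (13S)-6α,15-bis(tert-butyldimethylsilyloxy)-8β,9β-epoxy-16-(4-methoxybenzyloxy)labdane-7β,13-diol | COc1ccc(COC[C@@](O)(CCO[Si](C)(C)C(C)(C)C)CC[C@@]23O[C@@]3(C)[C@@H](O)[C@H](O[Si](C)(C)C(C)(C)C)[C@H]4C(C)(C)CCC[C@]24C)cc1 | intermediate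
21 | (13S)-6α,15-bis(tert-butyldimethylsilyloxy)-9α,13-epoxy-16-(4-methoxybenzyloxy)labdane-7β,8β-diol | O[C@H]1[C@H](O[Si](C)(C)C(C)(C)C)[C@H]2C(C)(C)CCC[C@]2(C)[C@@]2(CC[C@@](COCc3ccc(OC)cc3)(CCO[Si](C)(C)C(C)(C)C)O2)[C@@]1(C)O | intermediate
22 | (13S)-7β-acetoxy-6α,15-bis(tert-butyldimethylsilyloxy)-9α,13-epoxy-16-(4-methoxybenzyloxy)labdan-8β-ol | CC(=O)O[C@H]1[C@H](O[Si](C)(C)C(C)(C)C)[C@H]2C(C)(C)CCC[C@]2(C)[C@@]2(CC[C@@](COCc3ccc(OC)cc3)(CCO[Si](C)(C)C(C)(C)C)O2)[C@@]1(C)O | intermediate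
23 | (13S)-7β-acetoxy-9α,13-epoxy-16-(4-methoxybenzyloxy)labdane-6α,8β,15-triol | CC(=O)O[C@H]1[C@H](O)[C@H]2C(C)(C)CCC[C@]2(C)[C@@]2(CC[C@@](COCc3ccc(OC)cc3)(CCO)O2)[C@@]1(C)O | intermediate
24 | (13S)-7β-acetoxy-9α,13-epoxy-8β-hydroxy-16-(4-methoxybenzyloxy)-6-oxolabdan-15-al | CC(=O)O[C@H]1C(=O)[C@H]2C(C)(C)CCC[C@]2(C)[C@@]2(CC[C@@](COCc3ccc(OC)cc3)(CC=O)O2)[C@@]1(C)O | intermediate
25 | (13S)-7β-acetoxy-9α,13-epoxy-8β,16-dihydroxy-6-oxolabdan-15-al | CC(=O)O[C@H]1C(=O)[C@H]2C(C)(C)CCC[C@]2(C)[C@@]2(CC[C@@](CO)(CC=O)O2)[C@@]1(C)O | intermediate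
26 | (13S)-7β-acetoxy-9α,13:15,16-diepoxy-8β,15-dihydroxylabdan-6-one (lactol, C15 anomers) | CC(=O)O[C@H]1C(=O)[C@H]2C(C)(C)CCC[C@]2(C)[C@@]2(CC[C@@]3(CC(O)OC3)O2)[C@@]1(C)O | intermediate
27 | 15-O-methanesulfonate of 26 | CC(=O)O[C@H]1C(=O)[C@H]2C(C)(C)CCC[C@]2(C)[C@@]2(CC[C@@]3(CC(OS(C)(=O)=O)OC3)O2)[C@@]1(C)O | intermediate
28 | (13S)-7β-acetoxy-9α,13:15,16-diepoxy-8β-hydroxylabd-14-en-6-one (CNP0284584.1) | CC(=O)O[C@H]1C(=O)[C@H]2C(C)(C)CCC[C@]2(C)[C@@]2(CC[C@@]3(C=COC3)O2)[C@@]1(C)O | target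

**Totals**
Total step count: 21. Longest linear sequence: 18 steps (1 → 4 by steps 1–3, then steps 7–21; equally 5 → 8 by steps 4–6, then steps 7–21).

**Three steps most likely to fail**

Step 7 (aldol). The basic enolate 9 may deprotonate the doubly activated C11–H of the β,γ-unsaturated aldehyde 4 instead of adding, and the adduct can revert by retro-aldol. The fallback sets out from alcohol 3 and replaces aldol plus deoxygenation by a direct enolate alkylation. Treatment of 3 with I2, PPh3 and imidazole (CH2Cl2, 0 °C) gives 12-iodo-13,14,15,16-tetranorlabd-8-ene F1. Alkylation of lithium enolate 9 (from 8 with LiN(iPr)2, THF/DMPU, −78 → −30 °C) with F1 occurs anti to tert-butyl in the same way and gives 12 directly, where it comes back to the route; steps 3, 7, 8 and 9 are then not needed.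

Step 16 (spirocyclisation). Under acid the ditertiary epoxide of 20 could ionise at C8 or undergo hydride or methyl shifts instead of being trapped at C9.

Step 21 (lactol dehydration). Sulfonylation–elimination may stall at an anomeric chloride, or the product may be lost through acid-promoted opening to the furan. The fallback sets out from lactol 26 and uses a syn-selenoxide elimination instead. PhSeH with BF3·OEt2 (cat., CH2Cl2, −40 °C) gives (13S)-7β-acetoxy-9α,13:15,16-diepoxy-8β-hydroxy-15-(phenylselanyl)labdan-6-one F2. Oxidation with 30% H2O2 and pyridine (CH2Cl2, 0 °C → rt) gives the corresponding selenoxide F3, which eliminates spontaneously towards C14, the only position with β-hydrogens, and comes back to the route at target 28.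

**Further compounds**
F1 | step 7 | 12-iodo-13,14,15,16-tetranorlabd-8-ene | ICCC1=C(C)CC[C@H]2C(C)(C)CCC[C@]12C
F2 | step 21 | (13S)-7β-acetoxy-9α,13:15,16-diepoxy-8β-hydroxy-15-(phenylselanyl)labdan-6-one (C15 epimers) | CC(=O)O[C@H]1C(=O)[C@H]2C(C)(C)CCC[C@]2(C)[C@@]2(CC[C@@]3(CC([Se]c4ccccc4)OC3)O2)[C@@]1(C)O
F3 | step 21 | selenoxide of F2 | CC(=O)O[C@H]1C(=O)[C@H]2C(C)(C)CCC[C@]2(C)[C@@]2(CC[C@@]3(CC([Se](=O)c4ccccc4)OC3)O2)[C@@]1(C)O
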